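**Retrosynthetic overview**
1. Target 31 comes from i-Bu2AlH opening of the seven-membered unsaturated lactone 29 (C1–O–C26). The lactone is closed by an intramolecular Horner–Wadsworth–Emmons reaction on ketone 28 and fixes the tetrasubstituted enal as Z.
2. The side chain is joined by Suzuki–Miyaura coupling (C15–C16) of ring B vinyl iodide 15 with ring A (E)-alkenylboronate 22.
3. Ring B comes from an intramolecular Diels–Alder reaction of 2-alkoxy-5-methylfuran 13 with its own (Z)-enoate. Ring B and a tetrahydropyran form together; the furan oxygen becomes C10–OH, the bridged ketal becomes the C7 ketone and C3–OH, and the ester becomes C26H2OH.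
4. 13 comes from Still–Gennari olefination of aldehyde 4 with menthyl phosphonate 12; boronate 22 comes from 2-methylcyclohex-2-enone (asymmetric conjugate addition/methylation, methylenation, epoxide-to-aldehyde rearrangement, Takai–Utimoto).
5. Ring order: ring A is carried from the starting cyclohexenone in its own branch; ring B and the temporary pyran form in one step; the temporary lactone forms last.

Assumption and labels: the target is taken as the open hydroxy-aldehyde drawn (lactol 30 opens on its own). C1 = CHO, C2 = C(Me)=, C3–C5 = hydroxypropyl (C3 bears OH), C6–C11 = ring B (C7 = alkylidene carbon, C10 = C(Me)OH, C11 quaternary), C26 = CH2OH on C11, C12–C17 = chain to ring A.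

**Route**

Step 1
Reactants: 1 2-bromo-5-methylfuran; 2 butane-1,4-diol (5 equiv)
Product: 3 4-[(5-methylfuran-2-yl)oxy]butan-1-ol
Conditions: CuI (10 mol%), 3,4,7,8-tetramethyl-1,10-phenanthroline (20 mol%), Cs2CO3, toluene, 100 °C
Reagents that add atoms: none
Why: Ullmann-type copper-catalysed C–O coupling of a heteroaryl bromide with a primary alcohol, the excess diol giving the mono-ether.

Step 2
Reactants: 3 4-[(5-methylfuran-2-yl)oxy]butan-1-ol
Product: 4 4-[(5-methylfuran-2-yl)oxy]butanal
Conditions: SO3·pyridine, DMSO, i-Pr2NEt, CH2Cl2, 0 °C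
Reagents that add atoms: none
Why: Parikh–Doering oxidation is non-acidic and does not attack the electron-rich alkoxyfuran.

Step 3
Reactants: 5 methyl 2-[bis(2,2,2-trifluoroethoxy)phosphoryl]acetate; 6 (1R,2S,5R)-(−)-menthol
Product: 7 (1R,2S,5R)-menthyl 2-[bis(2,2,2-trifluoroethoxy)phosphoryl]acetate
Conditions: DMAP (0.3 equiv), toluene, 110 °C, 4 Å molecular sieves
Reagents that add atoms: none
Why: DMAP-catalysed transesterification of a phosphonoacetate installs the chiral ester that later makes the two mirror-image cycloadducts diastereomers.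

Step 4
Reactants: 8 pent-3-yn-1-ol
Product: 10 (E)-4-iodopent-3-en-1-ol, via alkenylzirconocene 9 (not isolated)
Conditions: Cp2Zr(H)Cl (2.3 equiv), THF, rt to 40 °C; then I2, 0 °C
Reagents that add atoms: iodine, I-I
Why: Hydrozirconation (syn addition, zirconium on the methyl-bearing carbon after equilibration) and iodination with retention give the E trisubstituted alkene that becomes C14=C15.

Step 5
Reactants: 10 (E)-4-iodopent-3-en-1-ol
Product: 11 (E)-2,5-diiodopent-2-ene
Conditions: I2, PPh3, imidazole, CH2Cl2, 0 °C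
Reagents that add atoms: iodine, I-I
Why: Appel-type iodination of the primary alcohol leaves the vinyl iodide untouched.

Step 6
Reactants: 7 (1R,2S,5R)-menthyl 2-[bis(2,2,2-trifluoroethoxy)phosphoryl]acetate; 11 (E)-2,5-diiodopent-2-ene
Product: 12 (1R,2S,5R)-menthyl (5E)-2-[bis(2,2,2-trifluoroethoxy)phosphoryl]-6-iodohept-5-enoate
Conditions: NaH, DMF, 0 °C to rt
Reagents that add atoms: none
Why: C-alkylation of the stabilised phosphonoacetate anion occurs only at the primary sp3 iodide; the new α-centre is lost in step 7.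

Step 7
Reactants: 12 (1R,2S,5R)-menthyl (5E)-2-[bis(2,2,2-trifluoroethoxy)phosphoryl]-6-iodohept-5-enoate; 4 4-[(5-methylfuran-2-yl)oxy]butanal
Product: 13 (1R,2S,5R)-menthyl (2Z)-2-[(3E)-4-iodopent-3-en-1-yl]-6-[(5-methylfuran-2-yl)oxy]hex-2-enoate
Conditions: KN(SiMe3)2, 18-crown-6, THF, −78 °C
Reagents that add atoms: none
Why: Still–Gennari olefination gives the Z trisubstituted enoate (ester cis to the C5 chain), the geometry that later places C26 and C5 cis on ring B.

Step 8 (key step)
Reactants: 13 (1R,2S,5R)-menthyl (2Z)-2-[(3E)-4-iodopent-3-en-1-yl]-6-[(5-methylfuran-2-yl)oxy]hex-2-enoate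
Product: 15 menthyl ester of the ring B methyl ketal (cis-fused pyran C7–O–C3; C8=C9; C10 Me/OH; C11 ester and iodopentenyl chain), via bridged cycloadduct 14 (not isolated)
Conditions: toluene (0.01 M), BHT, K2CO3 (solid), 100 °C; then MeOH, PPTS (10 mol%), 0 °C to rt; chromatography
Reagents that add atoms: methanol, CO
Why: Proposed new method: intramolecular Diels–Alder reaction of a 2-alkoxyfuran in which the four-atom O–C3–C4–C5 tether can only span the exo face, so C5 and (because the enoate is Z) the ester carbon C26 end up syn to the oxygen bridge that becomes the C10 hydroxyl, which sets C6, C10 and C11 in the relative configuration of the target in one suprafacial event, and acid-catalysed methanolysis of the strained bridged ketal makes the cycloaddition irreversible; the closest known reaction type is the intramolecular Diels–Alder reaction of 2-amidofurans followed by opening of the oxygen bridge; the menthyl ester is expected to give little facial bias (two exo adducts near 1:1), but it makes them diastereomers, and the one drawn is separated here.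

Step 9
Reactants: 16 2-methylcyclohex-2-en-1-one
Product: 18 (3S)-2,2,3-trimethylcyclohexan-1-one, via magnesium enolate 17 (not isolated)
Conditions: MeMgBr, Cu(OTf)2 (3 mol%), chiral N-heterocyclic carbene ligand (4 mol%, enantiomer giving the 3S adduct), Et2O, −30 °C; then MeI, DMPU, −30 °C to rt
Reagents that add atoms: methylmagnesium bromide, C[Mg]Br; iodomethane, CI
Why: Copper-catalysed asymmetric conjugate addition sets the methyl-bearing stereocentre under ligand control, and the regiodefined enolate is C-methylated to the gem-dimethyl carbon.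

Step 10
Reactants: 18 (3S)-2,2,3-trimethylcyclohexan-1-one
Product: 19 (3S)-2,2,3-trimethyl-6-methylidenecyclohexan-1-one
Conditions: (CH2O)n, N-methylanilinium trifluoroacetate, THF, 65 °C
Reagents that add atoms: formaldehyde, C=O
Why: Mannich-type α-methylenation at the only enolisable α-carbon; the stereocentre is not α to the carbonyl.

Step 11
Reactants: 19 (3S)-2,2,3-trimethyl-6-methylidenecyclohexan-1-one
Product: 20 (5S)-4,4,5-trimethyl-8-methylidene-1-oxaspiro[2.5]octane
Conditions: Me3S+ I−, n-BuLi, THF, −10 °C to rt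
Reagents that add atoms: trimethylsulfonium iodide, C[S+](C)C.[I-]
Why: Corey–Chaykovsky epoxidation; the sulfonium methylide adds 1,2 to the enone carbonyl by axial attack (CH2 axial, oxygen equatorial).

Step 12
Reactants: 20 (5S)-4,4,5-trimethyl-8-methylidene-1-oxaspiro[2.5]octane
Product: 21 (1R,3S)-2,2,3-trimethyl-6-methylidenecyclohexane-1-carbaldehyde
Conditions: BF3·OEt2 (0.2 equiv), CH2Cl2, −78 °C, 10 min; Et3N
Reagents that add atoms: none
Why: Meinwald rearrangement: the allylic tertiary C–O bond ionises and a hydride shifts from the oxirane CH2 anti to the departing equatorial oxygen, leaving the formyl group equatorial and cis to the ring methyl (also the more stable epimer).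

Step 13
Reactants: 21 (1R,3S)-2,2,3-trimethyl-6-methylidenecyclohexane-1-carbaldehyde
Product: 22 pinacol (E)-2-[(1R,3S)-2,2,3-trimethyl-6-methylidenecyclohexyl]ethenylboronate
Conditions: CrCl2, Cl2CHB(pin), LiI, THF, rt
Reagents that add atoms: 2-(dichloromethyl)-4,4,5,5-tetramethyl-1,3,2-dioxaborolane, ClC(Cl)B1OC(C)(C)C(C)(C)O1
Why: Takai–Utimoto olefination is non-basic and E-selective, so the epimerisable α-centre and the exocyclic alkene are untouched.

Step 14
Reactants: 15 menthyl ester of the ring B methyl ketal with (E)-vinyl iodide; 22 pinacol (E)-alkenylboronate of ring A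
Product: 23 coupled menthyl ester ketal with the complete (14E,16E)-diene chain and ring A
Conditions: Pd(PPh3)4 (5 mol%), TlOEt, THF/H2O 3:1, rt
Reagents that add atoms: none
Why: Suzuki–Miyaura coupling proceeds with retention at both alkenes and tolerates the ester, ketal and free tertiary alcohol.

Step 15
Reactants: 23 coupled menthyl ester ketal
Product: 24 ketal alcohol (C26H2OH free)
Conditions: LiAlH4, THF, 0 °C to rt; aqueous NaOH work-up
Reagents that add atoms: none
Why: Ester reduction frees C26H2OH and removes the auxiliary while the ketal still masks the C7 ketone and the C3 oxygen.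

Step 16
Reactants: 24 ketal alcohol; 25 2-(diethoxyphosphoryl)propanoic acid
Product: 27 enone C26 phosphonopropanoate with free hydroxypropyl arm, via acylated ketal 26 (not isolated)
Conditions: EDC·HCl, DMAP (20 mol%), CH2Cl2, rt; then PPTS, acetone/H2O 4:1, 40 °C
Reagents that add atoms: water, O
Why: Carbodiimide (Steglich-type) esterification hits the only free primary alcohol (C3–O is locked in the ketal, the tertiary OH is inert), then hydrolysis of the allylic mixed ketal unmasks the C7 enone and C3–OH.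

Step 17
Reactants: 27 enone C26 phosphonopropanoate
Product: 28 saturated C7 ketone phosphonopropanoate
Conditions: [(Ph3P)CuH]6 (0.5 equiv), H2O (5 equiv), toluene, rt
Reagents that add atoms: none
Why: Stryker conjugate reduction removes only the enone C8=C9 bond; the unconjugated diene and exocyclic alkene do not react.

Step 18
Reactants: 28 saturated C7 ketone phosphonopropanoate
Product: 29 seven-membered α,β-unsaturated lactone (C1(=O)–O–C26; C2=C7)
Conditions: LiCl, i-Pr2NEt, MeCN (0.003 M), rt to 50 °C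
Reagents that add atoms: none
Why: Intramolecular Horner–Wadsworth–Emmons reaction (Masamune–Roush conditions) onto the C7 ketone; the seven-membered ring allows only the geometry with C1 on the C6 side, which is the Z enal of the target.

Step 19
Reactants: 29 seven-membered α,β-unsaturated lactone
Product: 31 target, via lactol 30 (not isolated)
Conditions: i-Bu2AlH (5 equiv), CH2Cl2, −78 °C; MeOH, aqueous potassium sodium tartrate (KNaC4H4O6)
Reagents that add atoms: none
Why: Half-reduction of the lactone gives the lactol, which opens to the free hydroxy-enal with the Z geometry retained and C26H2OH released.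

**Compound list**

1 | 2-bromo-5-methylfuran | Cc1ccc(Br)o1 | starting material
2 | butane-1,4-diol | OCCCCO | starting material
3 | 4-[(5-methylfuran-2-yl)oxy]butan-1-ol | Cc1ccc(OCCCCO)o1 | intermediate
4 | 4-[(5-methylfuran-2-yl)oxy]butanal | Cc1ccc(OCCCC=O)o1 | intermediate
5 | methyl 2-[bis(2,2,2-trifluoroethoxy)phosphoryl]acetate | COC(=O)CP(=O)(OCC(F)(F)F)OCC(F)(F)F | starting material
6 | (1R,2S,5R)-(−)-menthol | CC(C)[C@@H]1CC[C@@H](C)C[C@H]1O | starting material
7 | (1R,2S,5R)-menthyl 2-[bis(2,2,2-trifluoroethoxy)phosphoryl]acetate | CC(C)[C@@H]1CC[C@@H](C)C[C@H]1OC(=O)CP(=O)(OCC(F)(F)F)OCC(F)(F)F | intermediate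
8 | pent-3-yn-1-ol | CC#CCCO | starting material
9 | (E)-alkenyl–Zr(Cl)Cp2 species from 8, hydroxyl present as its Cp2Zr(Cl) alkoxide | C/C(=C\CCO[Zr](Cl)(C1C=CC=C1)C1C=CC=C1)[Zr](Cl)(C1C=CC=C1)C1C=CC=C1 | intermediate (not isolated)
10 | (E)-4-iodopent-3-en-1-ol | C/C(I)=C\CCO | intermediate
11 | (E)-2,5-diiodopent-2-ene | C/C(I)=C\CCI | intermediate
12 | (1R,2S,5R)-menthyl (5E)-2-[bis(2,2,2-trifluoroethoxy)phosphoryl]-6-iodohept-5-enoate (C2 epimers) | C/C(I)=C\CCC(C(=O)O[C@@H]1C[C@H](C)CC[C@H]1C(C)C)P(=O)(OCC(F)(F)F)OCC(F)(F)F | intermediate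
13 | (1R,2S,5R)-menthyl (2Z)-2-[(3E)-4-iodopent-3-en-1-yl]-6-[(5-methylfuran-2-yl)oxy]hex-2-enoate | C/C(I)=C\CC/C(C(=O)O[C@@H]1C[C@H](C)CC[C@H]1C(C)C)=C/CCCOc1ccc(C)o1 | intermediate
14 | bridged exo cycloadduct: 7-oxabicyclo[2.2.1]hept-2-ene (O bridge C7–O–C10) fused to a tetrahydropyran (C7–O–C3–C4–C5–C6); C5 and the menthyl ester on C11 syn to the O bridge | C/C(I)=C\CC[C@@]1(C(=O)O[C@@H]2C[C@H](C)CC[C@H]2C(C)C)[C@@H]2CCCO[C@@]23C=C[C@]1(C)O3 | intermediate (not isolated)
15 | menthyl ester of ring B methyl ketal: C7(OMe) tied to C3–O in a cis-fused pyran, C8=C9, C10 (Me)(OH), C11 bearing CO2-menthyl and the (E)-4-iodopent-3-enyl chain; C6, C10, C11 as in the target; C7 anomers (mainly axial OMe) | C/C(I)=C\CC[C@@]1(C(=O)O[C@@H]2C[C@H](C)CC[C@H]2C(C)C)[C@@H]2CCCOC2(OC)C=C[C@]1(C)O | intermediate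
16 | 2-methylcyclohex-2-en-1-one | CC1=CCCCC1=O | starting material
17 | bromomagnesium (3S)-2,3-dimethylcyclohex-1-en-1-olate | Br[Mg]OC1=C(C)[C@@H](C)CCC1 | intermediate (not isolated)
18 | (3S)-2,2,3-trimethylcyclohexan-1-one | O=C1CCC[C@H](C)C1(C)C | intermediate
19 | (3S)-2,2,3-trimethyl-6-methylidenecyclohexan-1-one | O=C1C(=C)CC[C@H](C)C1(C)C | intermediate
20 | (5S)-4,4,5-trimethyl-8-methylidene-1-oxaspiro[2.5]octane (spiro centre: mainly CH2 axial, consumed in step 12) | C=C1CC[C@H](C)C(C)(C)C12CO2 | intermediate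
21 | (1R,3S)-2,2,3-trimethyl-6-methylidenecyclohexane-1-carbaldehyde | C=C1CC[C@H](C)C(C)(C)[C@@H]1C=O | intermediate
22 | 4,4,5,5-tetramethyl-2-{(E)-2-[(1R,3S)-2,2,3-trimethyl-6-methylidenecyclohexyl]ethenyl}-1,3,2-dioxaborolane | C=C1CC[C@H](C)C(C)(C)[C@@H]1/C=C/B1OC(C)(C)C(C)(C)O1 | intermediate
23 | coupled menthyl ester ketal: as 15 with the iodide replaced by the (E)-2-(ring A)ethenyl group, giving the (14E,16E)-diene | C=C1CC[C@H](C)C(C)(C)[C@@H]1/C=C/C(C)=C/CC[C@@]1(C(=O)O[C@@H]2C[C@H](C)CC[C@H]2C(C)C)[C@@H]2CCCOC2(OC)C=C[C@]1(C)O | intermediate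
24 | ketal alcohol: as 23 with the ester reduced to C26H2OH | C=C1CC[C@H](C)C(C)(C)[C@@H]1/C=C/C(C)=C/CC[C@@]1(CO)[C@@H]2CCCOC2(OC)C=C[C@]1(C)O | intermediate
25 | 2-(diethoxyphosphoryl)propanoic acid | CCOP(=O)(OCC)C(C)C(O)=O | starting material
26 | C26 2-(diethoxyphosphoryl)propanoate of ketal alcohol 24 | C=C1CC[C@H](C)C(C)(C)[C@@H]1/C=C/C(C)=C/CC[C@@]1(COC(=O)C(C)P(=O)(OCC)OCC)[C@@H]2CCCOC2(OC)C=C[C@]1(C)O | intermediate (not isolated)
27 | enone: C7 ketone, C8=C9, free 3-hydroxypropyl on C6, C10 (Me)(OH), C26 phosphonopropanoate | C=C1CC[C@H](C)C(C)(C)[C@@H]1/C=C/C(C)=C/CC[C@@]1(COC(=O)C(C)P(=O)(OCC)OCC)[C@H](CCCO)C(=O)C=C[C@]1(C)O | intermediate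
28 | saturated ketone: as 27 with C8–C9 reduced | C=C1CC[C@H](C)C(C)(C)[C@@H]1/C=C/C(C)=C/CC[C@@]1(COC(=O)C(C)P(=O)(OCC)OCC)[C@H](CCCO)C(=O)CC[C@]1(C)O | intermediate
29 | seven-membered lactone: C26–O–C1(=O)–C2(Me)=C7, bridging C11 and C7 of ring B | C=C1CC[C@H](C)C(C)(C)[C@@H]1/C=C/C(C)=C/CC[C@@]1(COC(=O)C(C)=C2CC[C@]1(C)O)[C@@H]2CCCO | intermediate
30 | lactol of 29 (C1 hemiacetal, epimers) | C=C1CC[C@H](C)C(C)(C)[C@@H]1/C=C/C(C)=C/CC[C@@]1(COC(O)C(C)=C2CC[C@]1(C)O)[C@@H]2CCCO | intermediate (not isolated)
31 | (2Z)-2-[(2R,3S,4S)-4-hydroxy-3-(hydroxymethyl)-2-(3-hydroxypropyl)-4-methyl-3-{(3E,5E)-4-methyl-6-[(1R,3S)-2,2,3-trimethyl-6-methylidenecyclohexyl]hexa-3,5-dien-1-yl}cyclohexylidene]propanal | C=C1CC[C@H](C)C(C)(C)[C@@H]1/C=C/C(C)=C/CC[C@@]1(CO)[C@H](CCCO)/C(=C(/C)C=O)CC[C@]1(C)O | target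

**Totals**
Total steps: 19. Longest linear sequence: 11 steps (steps 4, 5, 6, 7, 8, 14, 15, 16, 17, 18, 19; the ring A branch, steps 9–13 then 14–19, is equally long).

**Three steps most likely to fail, with fallbacks**

Step 8 (furan Diels–Alder). The bond C10–C11 joins two fully substituted carbons, and the furan adduct can revert. The fallback sets out from 13 and comes back at 15. Dilute aqueous HCl in THF hydrolyses the alkoxyfuran of 13 to the 4-oxopentanoate ester F1. Soft enolisation with Me3SiOTf/Et3N gives the acyclic bis(trimethylsilyl) dienol ether F2, a diene that needs no dearomatisation and cannot cyclorevert. Heating F2 in toluene gives the intramolecular Diels–Alder adduct, the cyclohexene bis-silyl ether F3 (same exo-tether arrangement with both oxygens inside the diene). MeOH/PPTS then exchanges the silyl ketal for the methyl ketal and frees the tertiary alcohol, which is 15; the menthyl diastereomers are separated there as before.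

Step 18 (seven-membered ring by Horner–Wadsworth–Emmons on a hindered ketone). The fallback sets out from 24 and comes back at 31, giving up the template. PPTS in aqueous acetone hydrolyses the ketal of 24 to the enone triol F5, and [(Ph3P)CuH]6 reduces it to the ketone triol F6. Excess 1-ethoxy-2-lithioprop-1-ene (from 2-bromo-1-ethoxyprop-1-ene and t-BuLi) with CeCl3 adds to the C7 ketone to give the tertiary allylic alcohol F7. Dilute HCl in THF hydrolyses the enol ether with allylic transposition to the enal as a Z/E mixture. The Z isomer 31 is separated, and the E isomer is recycled by photoisomerisation.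

Step 12 (Lewis-acid rearrangement of the vinyl epoxide; risk of conjugation or allylic substitution). The fallback sets out from 20 and comes back at 21. Pd2(dba)3·CHCl3/PBu3 with HCO2H–Et3N hydrogenolyses the vinyl epoxide through the π-allyl complex, delivering hydride to the tertiary terminus with inversion, to give [(1R,3S)-2,2,3-trimethyl-6-methylidenecyclohexyl]methanol F4. Dess–Martin periodinane with NaHCO3 oxidises F4 to 21.

**Further compounds**
F1 | step 8 | (1R,2S,5R)-menthyl (2Z)-2-[(3E)-4-iodopent-3-en-1-yl]-6-(4-oxopentanoyloxy)hex-2-enoate | C/C(I)=C\CC/C(C(=O)O[C@@H]1C[C@H](C)CC[C@H]1C(C)C)=C/CCCOC(=O)CCC(C)=O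
F2 | step 8 | bis(trimethylsilyl) dienol ether of F1: 1-alkoxy-1,4-bis(trimethylsilyloxy)penta-1,3-diene (diene geometry not fixed) | C/C(I)=C\CC/C(C(=O)O[C@@H]1C[C@H](C)CC[C@H]1C(C)C)=C/CCCOC(O[Si](C)(C)C)=CC=C(C)O[Si](C)(C)C
F3 | step 8 | cyclohexene bis-silyl ether: as 15 with C7 OSiMe3 in place of OMe and C10 OSiMe3 in place of OH | C/C(I)=C\CC[C@@]1(C(=O)O[C@@H]2C[C@H](C)CC[C@H]2C(C)C)[C@@H]2CCCOC2(O[Si](C)(C)C)C=C[C@]1(C)O[Si](C)(C)C
F4 | step 12 | [(1R,3S)-2,2,3-trimethyl-6-methylidenecyclohexyl]methanol | C=C1CC[C@H](C)C(C)(C)[C@@H]1CO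
F5 | step 18 | enone triol: C7 ketone, C8=C9, free C3–OH, C10–OH and C26–OH | C=C1CC[C@H](C)C(C)(C)[C@@H]1/C=C/C(C)=C/CC[C@@]1(CO)[C@H](CCCO)C(=O)C=C[C@]1(C)O
F6 | step 18 | ketone triol: as F5 with C8–C9 saturated | C=C1CC[C@H](C)C(C)(C)[C@@H]1/C=C/C(C)=C/CC[C@@]1(CO)[C@H](CCCO)C(=O)CC[C@]1(C)O
F7 | step 18 | tertiary allylic alcohol: C7(OH) bearing the 1-ethoxyprop-1-en-2-yl group (C7 and enol ether geometry not fixed) | C=C1CC[C@H](C)C(C)(C)[C@@H]1/C=C/C(C)=C/CC[C@@]1(CO)[C@H](CCCO)C(O)(C(C)=COCC)CC[C@]1(C)O
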